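common to all: starting material 0.25 M (in portions, 4); first nucleophile 0.225 M; protic impurity 0.0125 M
- theta: second nucleophile 0.75 M; capture agent 2.5 mM; run made earlier; portions every 8.0 s
- eta: second nucleophile 0.75 M; capture agent 10 mM; run made earlier; portions every 8.0 s
- gamma: second nucleophile 0.38 M; capture agent 5 mM; run made earlier; portions every 8.0 s
- Sunday's: second nucleophile 0.750 M; capture agent 5.00 mM; the portions of starting material follow each other after 8.0 s, the first at the start; time 6.0 min
- Tuesday's: second nucleophile 0.750 M; capture agent 5.00 mM; the portions of starting material follow each other after 8.0 s, the first at the start; time 2.0 min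

| run | time / s | other capture product / % | open intermediate / % | target / % | starting material / % |
|---|---|---|---|---|---|
| theta | 10.0 | 0 | 0.1 | 3.3 | 45.7 |
| theta | 25.0 | 0 | 0.2 | 0 | 91.4 |
| theta | 40.0 | 0.6 | 0.6 | 3.8 | 88.6 |
| theta | 60.0 | 2.6 | 0 | 8.1 | 84.9 |
| theta | 90.0 | 2.4 | 2.0 | 9.8 | 78.5 |
| eta | 10.0 | 0 | 0.8 | 0.4 | 44.9 |
| eta | 25.0 | 0.7 | 1.5 | 1.5 | 93.5 |
| eta | 40.0 | 1.9 | 0 | 3.3 | 88.9 |
| eta | 60.0 | 1.1 | 2.6 | 9.4 | 85.4 |
| eta | 90.0 | 5.2 | 0.7 | 10.8 | 80.6 |
| gamma | 10.0 | 0 | 0.5 | 0 | 46.2 |
| gamma | 25.0 | 0 | 2.3 | 2.4 | 91.4 |
| gamma | 40.0 | 0.5 | 1.4 | 3.2 | 87.9 |
| gamma | 60.0 | 0.5 | 0.7 | 8.3 | 85.2 |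
| gamma | 90.0 | 1.1 | 0 | 11.7 | 78.9 |

(standard deviation of a reading: 1 percentage point)



- which of these there is most of at the end, counted by the starting material in it, Sunday's (open intermediate / target / other capture product / starting material)
- which of these there is most of at the end, counted by the starting material in it, Tuesday's (open intermediate / target / other capture product / starting material)
- the largest of these amounts at the end, in percent of the starting material charged, Sunday's
- the largest of these amounts at the end, in percent of the starting material charged, Tuesday's

1. In the theta, eta and gamma runs the capture agent went from 2.5 mM to 10 mM and the second nucleophile down to 0.38 M, yet starting material at 90.0 s reads 78.5 %, 80.6 % and 78.9 %, a spread of 2.1 percentage points against a scatter of 1 point, so the three runs are averaged. The last portion enters at 24.0 s, so the reading at 25.0 s, on average 92.1 %, is the first with the whole charge in, and it falls to 79.3 % at 90.0 s. The logarithm of that ratio over the time between the readings gives 0.138 min⁻¹, the loss constant: the fraction of starting material lost per unit time once the charge is complete.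

2. Floor: the three runs share 0.225 M of first nucleophile, so they do not test its part, and this reckoning supposes that the loss runs through it. Frozen at its level (pseudo-first-order), it keeps the constant fixed and the decay exponential, which puts the floor at 42.7 % for Sunday's flask and 74.1 % for Tuesday's.

3. Ceiling: the first nucleophile is charged at 90.0 % of the starting material charged, close to the 92.1 % of starting material read at 25.0 s, so the other extreme lets it fall one for one and the constant shrink with the starting material. The amount is then the value at 25.0 s divided by one plus the constant times the time elapsed, giving 52.1 % for Sunday's and 75.6 % for Tuesday's. The midpoints, 47.4 % and 74.8 %, are the values this reckoning commits to.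

4. Ranking: the protic impurity can take 5.00 % of the charge, and at 90.0 s the theta and eta runs, which share Sunday's second nucleophile, read 73.0 % of the two capture products as target. Setting aside the open intermediate, on average 0.900 % at 90.0 s, this reckoning puts target at 38.2 % for Sunday's floor, less than the starting material.

5. The forecast names starting material for both flasks, with 50 % for Sunday's, inside the bracket reckoned here for that flask, and 74 % for Tuesday's, on the floor reckoned here: “Starting material should lead both times”.

6. Sunday's flask holds most starting material, 48.6 %, and Tuesday's most starting material, 75.1 %, each inside its bracket.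

    starting material ⇌ open intermediate (K = 0.0138, k = 0.00772 s⁻¹)
    first nucleophile + open intermediate → target (k = 0.848 M⁻¹ s⁻¹)
    second nucleophile + open intermediate → other capture product (k = 0.0536 M⁻¹ s⁻¹)
    starting material + protic impurity → quenched substrate (k = 2.28 M⁻¹ s⁻¹)
    open intermediate + capture agent → trapped intermediate (k = 0.0835 M⁻¹ s⁻¹)

Sunday's target stands at 36.2 %, with 5.00 % as quenched substrate. Scaled in proportion to the first nucleophile, the loss constant becomes 0.233 min⁻¹ for Sunday's flask with 0.38 M of it, and the same two formulas, started from the same value at 25.0 s, give that neighbour 25.1 % and 40.1 %. That neighbour ends with 37.4 % of starting material and 49.8 % of target.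

The data stem from a simulated flask on assumed constants, noise included.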